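Retrosynthesis: three bonds of the benzene ring are cut at once, C8a–C4a, C5–C6 and C6–C7 (intramolecular Dötz benzannulation, which also opens the 2H-pyran ring), then O1–C8a (alkoxy exchange at a carbene carbon), C4–C4a (Sonogashira) and C8–C8a (organolithium addition to Cr(CO)6); C6 and C8a are both former CO ligands.
Enabling feature: O1 on C8a lies para to the free hydroxyl on C6, the alkoxy/hydroxy pattern of a Dötz phenol, and the O1–C2–C3=C4 part of the pyran ring joins that oxygen to C4a, so it can serve as the tether between carbene oxygen and alkyne.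
Forward: phytol is converted into a (Z)-enynyl tertiary carbinol (epoxide, epoxy chloride, alkynol, iodoalkyne, Z-iodoalkene, enyne), which is attached through its oxygen to an isopropenyl chromium carbene; the pyran and benzene rings then close together in the last step.
Stereochemistry: 4'R and 8'R are those of natural phytol; C2 (S) is set by Sharpless epoxidation with L-(+)-diethyl tartrate and its C–O bond is never broken afterwards; the Z alkene comes from syn reduction of an iodoalkyne.

Key step: step 9

Remark: chromium carbonyl complexes are written in SMILES with formal Cr=C and Cr=C=O double bonds, and the η6-arene complex 17 as arene and Cr(CO)3 joined by a dot; this is notation only.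

Step 1
Reactants: 1 (2E,7R,11R)-phytol
Product: 2 (2S,3S,7R,11R)-2,3-epoxy-3,7,11,15-tetramethylhexadecan-1-ol
Conditions: Ti(OiPr)4 (10 mol %), L-(+)-diethyl tartrate (12 mol %), t-BuOOH (decane), 4 Å molecular sieves, CH2Cl2, −20 °C
Reagents that add atoms: tert-butyl hydroperoxide, CC(C)(C)OO
Why: Sharpless asymmetric epoxidation of an E-trisubstituted allylic alcohol is reagent-controlled, and L-(+)-diethyl tartrate should deliver oxygen to the face that gives the (2S,3S)-epoxide (as with geraniol), the remote 7R and 11R centres being spectators.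

Step 2
Reactants: 2 (2S,3S,7R,11R)-2,3-epoxy-3,7,11,15-tetramethylhexadecan-1-ol
Product: 3 (2R,3S,7R,11R)-1-chloro-2,3-epoxy-3,7,11,15-tetramethylhexadecane
Conditions: PPh3, CCl4, NaHCO3, reflux
Reagents that add atoms: carbon tetrachloride, ClC(Cl)(Cl)Cl
Why: Appel chlorination replaces the primary hydroxyl through its alkoxyphosphonium salt under buffered, nearly neutral conditions that leave the trisubstituted epoxide untouched (the C2 descriptor changes to R only because chlorine raises the priority of C1).

Step 3
Reactants: 3 (2R,3S,7R,11R)-1-chloro-2,3-epoxy-3,7,11,15-tetramethylhexadecane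
Product: 5 (3S,7R,11R)-3,7,11,15-tetramethylhexadec-1-yn-3-ol, via lithium chlorovinyl alkoxide 4 (not isolated)
Conditions: n-BuLi (3.2 equiv), THF, −40 → −20 °C; then H2O
Reagents that add atoms: none
Why: Base-induced fragmentation of a 2,3-epoxy chloride to an alkynyl carbinol: lithiation next to chlorine opens the epoxide by β-elimination, a second equivalent removes HCl and a third holds the alkyne as its acetylide, and since the C3–O bond is never broken C3 should stay S.

Step 4
Reactants: 5 (3S,7R,11R)-3,7,11,15-tetramethylhexadec-1-yn-3-ol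
Product: 6 (3S,7R,11R)-1-iodo-3,7,11,15-tetramethylhexadec-1-yn-3-ol
Conditions: N-iodosuccinimide, AgNO3 (10 mol %), acetone, 25 °C, dark
Reagents that add atoms: N-iodosuccinimide, O=C1CCC(=O)N1I
Why: Silver-catalysed electrophilic iodination of a terminal alkyne (silver acetylide intercepted by N-iodosuccinimide) is mild and should tolerate the free tertiary alcohol.

Step 5
Reactants: 6 (3S,7R,11R)-1-iodo-3,7,11,15-tetramethylhexadec-1-yn-3-ol
Product: 7 (1Z,3S,7R,11R)-1-iodo-3,7,11,15-tetramethylhexadec-1-en-3-ol
Conditions: 2-nitrobenzenesulfonylhydrazide, Et3N, THF/i-PrOH, 25 °C, dark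
Reagents that add atoms: none
Why: Diimide reduction: diimide released in situ transfers H2 in a concerted syn fashion to the iodoalkyne, which should give the Z-iodoalkene without C–I hydrogenolysis, the polarised iodoalkyne being reduced faster than the product alkene.

Step 6
Reactants: 7 (1Z,3S,7R,11R)-1-iodo-3,7,11,15-tetramethylhexadec-1-en-3-ol; 8 propyne
Product: 9 (4Z,6S,10R,14R)-6,10,14,18-tetramethylnonadec-4-en-2-yn-6-ol
Conditions: propyne (excess, THF solution), Pd(PPh3)2Cl2 (3 mol %), CuI (6 mol %), Et3N, THF, 0 → 25 °C
Reagents that add atoms: none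
Why: Sonogashira coupling of an alkenyl iodide with a terminal alkyne runs at room temperature with retention of the alkene geometry and tolerates a free tertiary alcohol.

Step 7
Reactants: 10 2-bromopropene; 11 hexacarbonylchromium Cr(CO)6
Product: 14 tetramethylammonium pentacarbonyl(2-methylprop-2-enoyl)chromate, via isopropenyllithium 12 (not isolated), via lithium acylchromate 13 (not isolated)
Conditions: t-BuLi (2 equiv), Et2O, −78 °C; Cr(CO)6, Et2O, −78 → 25 °C; then Me4NBr, H2O, 0 °C
Reagents that add atoms: tetramethylammonium bromide, C[N+](C)(C)C.[Br-]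
Why: Fischer acylmetalate synthesis: bromine–lithium exchange gives isopropenyllithium, which adds to a CO ligand of Cr(CO)6, and cation exchange should give the storable tetramethylammonium salt.

Step 8
Reactants: 14 tetramethylammonium pentacarbonyl(2-methylprop-2-enoyl)chromate; 9 (4Z,6S,10R,14R)-6,10,14,18-tetramethylnonadec-4-en-2-yn-6-ol
Product: 16 pentacarbonyl[(prop-1-en-2-yl){[(4Z,6S,10R,14R)-6,10,14,18-tetramethylnonadec-4-en-2-yn-6-yl]oxy}carbene]chromium, via acetoxycarbene complex 15 (not isolated)
Conditions: 14 (1.6 equiv), AcBr (1.5 equiv), CH2Cl2, −40 °C; then 9, −40 → −10 °C, dark; cold filtration through silica (hexane)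
Reagents that add atoms: none
Why: Proposed new method: O-acylation of the acylate gives the acetoxycarbene complex 15, whose carbene carbon is about as electrophilic as a mixed anhydride, so addition of the tertiary hydroxyl of 9 and loss of acetic acid (addition–elimination at the flat carbene carbon, no free acetyl bromide being left to ionise the alcohol) should give the tertiary alkoxycarbene with the carbinol C–O bond and its S configuration untouched; the closest known reaction type is the acyloxy/alkoxy exchange of acyloxycarbene chromium complexes with primary and hindered secondary alcohols, tertiary alcohols not being established.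

Step 9
Reactants: 16 pentacarbonyl[(prop-1-en-2-yl){[(4Z,6S,10R,14R)-6,10,14,18-tetramethylnonadec-4-en-2-yn-6-yl]oxy}carbene]chromium
Product: 18 (2S)-2,5,8-trimethyl-2-[(4R,8R)-4,8,12-trimethyltridecyl]-2H-chromen-6-ol, via arene chromium tricarbonyl complex 17 (not isolated)
Conditions: THF (0.005 M), 50 °C, argon, dark; then air, daylight, Et2O, 25 °C (brief)
Reagents that add atoms: none
Why: Proposed new method: thermal loss of one cis CO from 16 lets the tethered alkyne bind chromium and insert into the Cr=C bond (C8a–C4a), CO insertion into the resulting vinylcarbene gives a chromium-bound vinylketene (C5–C6), and 6π electrocyclisation onto the isopropenyl CH2 (C6–C7) followed by enolisation gives the phenol as its Cr(CO)3 complex 17, which air and light demetalate. The closest known reaction type is the intramolecular Dötz benzannulation of alkoxycarbene chromium complexes whose alkyne hangs on the carbene oxygen through a saturated chain of comparable length; a (Z)-alkene in the tether and a tertiary allylic oxygen substituent have not been shown. The 2H-pyran ring closes by intramolecular alkyne insertion through the oxygen tether (six-membered), and the benzene ring closes by electrocyclisation of the dienylketene and tautomerisation of the cyclohexadienone. No stereocentre is formed: C2 is the carbinol carbon of 9, whose C–O bond is not touched, and the planar chirality of 17 vanishes on demetalation. The step needs a single regiochemistry of insertion (methyl-bearing alkyne carbon next to the CO-derived C6), which the short Z-configured tether enforces because only the proximal alkyne carbon can reach the carbene carbon. It also needs benzannulation to outrun cyclopentannulation and ionisation of the allylic carbene ether, which the alkenyl chromium carbene, the donor solvent, neutral conditions and high dilution should favour.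

Compound list
1 | (2E,7R,11R)-3,7,11,15-tetramethylhexadec-2-en-1-ol (natural phytol) | OC/C=C(\C)CCC[C@H](C)CCC[C@H](C)CCCC(C)C | starting material
2 | (2S,3S,7R,11R)-2,3-epoxy-3,7,11,15-tetramethylhexadecan-1-ol | OC[C@@H]1O[C@@]1(C)CCC[C@H](C)CCC[C@H](C)CCCC(C)C | intermediate
3 | (2R,3S,7R,11R)-1-chloro-2,3-epoxy-3,7,11,15-tetramethylhexadecane | ClC[C@@H]1O[C@@]1(C)CCC[C@H](C)CCC[C@H](C)CCCC(C)C | intermediate
4 | lithium (3S,7R,11R)-1-chloro-3,7,11,15-tetramethylhexadec-1-en-3-olate, formed in situ (E drawn; the Z isomer reacts on likewise) | [Li+].[O-][C@@](C)(CCC[C@H](C)CCC[C@H](C)CCCC(C)C)/C=C/Cl | intermediate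
5 | (3S,7R,11R)-3,7,11,15-tetramethylhexadec-1-yn-3-ol | O[C@@](C)(CCC[C@H](C)CCC[C@H](C)CCCC(C)C)C#C | intermediate
6 | (3S,7R,11R)-1-iodo-3,7,11,15-tetramethylhexadec-1-yn-3-ol | O[C@@](C)(CCC[C@H](C)CCC[C@H](C)CCCC(C)C)C#CI | intermediate
7 | (1Z,3S,7R,11R)-1-iodo-3,7,11,15-tetramethylhexadec-1-en-3-ol | O[C@@](C)(CCC[C@H](C)CCC[C@H](C)CCCC(C)C)/C=C\I | intermediate
8 | propyne | CC#C | starting material
9 | (4Z,6S,10R,14R)-6,10,14,18-tetramethylnonadec-4-en-2-yn-6-ol | O[C@@](C)(CCC[C@H](C)CCC[C@H](C)CCCC(C)C)/C=C\C#CC | intermediate
10 | 2-bromopropene | C=C(C)Br | starting material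
11 | hexacarbonylchromium Cr(CO)6 | O=C=[Cr](=C=O)(=C=O)(=C=O)(=C=O)=C=O | starting material
12 | isopropenyllithium, formed in situ | [Li]C(C)=C | intermediate
13 | lithium pentacarbonyl(2-methylprop-2-enoyl)chromate, formed in situ | C=C(C)C([O-])=[Cr](=C=O)(=C=O)(=C=O)(=C=O)=C=O.[Li+] | intermediate
14 | tetramethylammonium pentacarbonyl(2-methylprop-2-enoyl)chromate | C=C(C)C([O-])=[Cr](=C=O)(=C=O)(=C=O)(=C=O)=C=O.C[N+](C)(C)C | intermediate
15 | pentacarbonyl[(acetoxy)(prop-1-en-2-yl)carbene]chromium, formed in situ | C=C(C)C(OC(C)=O)=[Cr](=C=O)(=C=O)(=C=O)(=C=O)=C=O | intermediate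
16 | pentacarbonyl[(prop-1-en-2-yl){[(4Z,6S,10R,14R)-6,10,14,18-tetramethylnonadec-4-en-2-yn-6-yl]oxy}carbene]chromium | C=C(C)C(O[C@@](C)(CCC[C@H](C)CCC[C@H](C)CCCC(C)C)/C=C\C#CC)=[Cr](=C=O)(=C=O)(=C=O)(=C=O)=C=O | intermediate
17 | tricarbonyl{η6-(2S)-2,5,8-trimethyl-2-[(4R,8R)-4,8,12-trimethyltridecyl]-2H-chromen-6-ol}chromium, formed in situ (chromium on either face) | Cc1cc(O)c(C)c2c1O[C@@](C)(CCC[C@H](C)CCC[C@H](C)CCCC(C)C)C=C2.[Cr](=C=O)(=C=O)=C=O | intermediate
18 | (2S)-2,5,8-trimethyl-2-[(4R,8R)-4,8,12-trimethyltridecyl]-2H-chromen-6-ol, (2S,4'R,8'R)-3,4-dehydro-β-tocopherol | Cc1cc(O)c(C)c2c1O[C@@](C)(CCC[C@H](C)CCC[C@H](C)CCCC(C)C)C=C2 | target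

Total step count: 9. Longest linear sequence: 8 steps (1 → 18 through steps 1 to 6, 8 and 9); step 7 is a one-step branch.

Steps most likely to fail

1. Step 8. The hindered tertiary hydroxyl may add to the acetoxycarbene carbon more slowly than the thermally labile acyloxy complex decomposes, or the product may ionise at its tertiary allylic C–O bond during isolation. The fallback uses known chemistry, sets out from 5 and returns at 18 without chromium. The potassium alkoxide of 5 (KHMDS, DMF, 0 → 25 °C) displaces fluoride from 4-fluoro-2,5-dimethylbenzaldehyde by nucleophilic aromatic substitution para to the formyl group, giving 2,5-dimethyl-4-{[(3S,7R,11R)-3,7,11,15-tetramethylhexadec-1-yn-3-yl]oxy}benzaldehyde F1. Baeyer–Villiger (Dakin-type) oxidation with 3-chloroperoxybenzoic acid in CH2Cl2 gives the aryl formate 2,5-dimethyl-4-{[(3S,7R,11R)-3,7,11,15-tetramethylhexadec-1-yn-3-yl]oxy}phenyl formate F2, and methanolysis (K2CO3, MeOH) gives 2,5-dimethyl-4-{[(3S,7R,11R)-3,7,11,15-tetramethylhexadec-1-yn-3-yl]oxy}phenol F3. Gold-catalysed 6-endo intramolecular hydroarylation of this aryl propargyl ether ((Ph3P)AuNTf2, CH2Cl2, 25 °C) should then close the pyran ring at the only free position ortho to the ether oxygen and give 18. The carbinol C–O bond is kept throughout (direct electrophilic hydroarylation, not the thermal Claisen pathway), so C2 should remain S.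

2. Step 9. The rigid enyne tether may slow alkyne insertion so that ionisation of the tertiary allylic carbene ether or CO-free cyclopentannulation takes over. The fallback uses known chemistry, sets out from 1 and returns at 18. Phytol 1 is oxidised with MnO2 (hexane, 25 °C) to (2E,7R,11R)-3,7,11,15-tetramethylhexadec-2-enal F4. This is condensed with 2,5-dimethylhydroquinone in the classical chromenylation (pyridine, 110 °C, or PhB(OH)2/AcOH in toluene at reflux; condensation to the ortho-quinone methide, then oxa-6π electrocyclisation). The hydroquinone is symmetric, so one constitution results, but C2 is not controlled: 18 should form together with its epimer (2R)-2,5,8-trimethyl-2-[(4R,8R)-4,8,12-trimethyltridecyl]-2H-chromen-6-ol F5. The two are separated by preparative HPLC on a cellulose carbamate chiral phase. This gives up stereocontrol at C2 in exchange for two established steps and a separation.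

3. Step 5. Over-reduction to the iodoalkane, loss of iodine, or incomplete conversion next to the hindered carbinol may erode the Z-iodoalkene. The fallback sets out from 6 (with 8) and returns at 9, bypassing steps 5 and 6. Cadiot–Chodkiewicz coupling of iodoalkyne 6 with propyne 8 (CuCl, NH2OH·HCl, n-BuNH2, MeOH/H2O, 0 °C) gives (6S,10R,14R)-6,10,14,18-tetramethylnonadeca-2,4-diyn-6-ol F6. Hydroxyl-assisted semi-reduction of the triple bond next to the carbinol with activated (Rieke) zinc in THF/MeOH/H2O should then give the (Z)-enynol 9 directly.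

Further compounds
F1 | step 8 | 2,5-dimethyl-4-{[(3S,7R,11R)-3,7,11,15-tetramethylhexadec-1-yn-3-yl]oxy}benzaldehyde | O=Cc1cc(C)c(O[C@@](C)(CCC[C@H](C)CCC[C@H](C)CCCC(C)C)C#C)cc1C
F2 | step 8 | 2,5-dimethyl-4-{[(3S,7R,11R)-3,7,11,15-tetramethylhexadec-1-yn-3-yl]oxy}phenyl formate | O=COc1cc(C)c(O[C@@](C)(CCC[C@H](C)CCC[C@H](C)CCCC(C)C)C#C)cc1C
F3 | step 8 | 2,5-dimethyl-4-{[(3S,7R,11R)-3,7,11,15-tetramethylhexadec-1-yn-3-yl]oxy}phenol | Oc1cc(C)c(O[C@@](C)(CCC[C@H](C)CCC[C@H](C)CCCC(C)C)C#C)cc1C
F4 | step 9 | (2E,7R,11R)-3,7,11,15-tetramethylhexadec-2-enal | O=C/C=C(\C)CCC[C@H](C)CCC[C@H](C)CCCC(C)C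
F5 | step 9 | (2R)-2,5,8-trimethyl-2-[(4R,8R)-4,8,12-trimethyltridecyl]-2H-chromen-6-ol | Cc1cc(O)c(C)c2c1O[C@](C)(CCC[C@H](C)CCC[C@H](C)CCCC(C)C)C=C2
F6 | step 5 | (6S,10R,14R)-6,10,14,18-tetramethylnonadeca-2,4-diyn-6-ol | O[C@@](C)(CCC[C@H](C)CCC[C@H](C)CCCC(C)C)C#CC#CC
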